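**Retrosynthetic overview**
1. Target ⇒ 2-substituted 4-quinolone carrying a terminal methyl ester. The gem-dimethyl carbinol is made last by double MeMgBr addition, so the tertiary alcohol never meets acid or 250 °C.
2. The pyridone ring is the only ring formed (the benzene ring comes intact from aniline). It is closed by a Conrad–Limpach cyclisation of a Z β-anilinoacrylate, made from aniline and a β-keto ester.
3. β-Keto ester ⇒ key C–C bond by an intermolecular decarboxylative crossed Claisen condensation (Masamune–Brooks) between the imidazolide of monomethyl tridecanedioate and magnesium methyl malonate.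
4. Half-ester ⇒ dimethyl tridecanedioate by half-saponification.

Assumption: the target has no stereocentre (the carbinol carbon carries two methyl groups), so "single enantiomer" is taken to mean the achiral compound as drawn. The only stereo-element on the route is the Z geometry of enamine 8, which disappears on cyclisation.

**Route**

Step 1
Reactants: 1 dimethyl tridecanedioate (dimethyl brassylate)
Product: 2 13-methoxy-13-oxotridecanoic acid (monomethyl tridecanedioate)
Conditions: Ba(OH)2·8H2O (0.5 equiv), MeOH, rt, 24 h; filter the precipitated salt; aq. HCl, Et2O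
Reagents that add atoms: barium hydroxide Ba(OH)2, SMILES [OH-].[Ba+2].[OH-] (the hydroxide oxygen becomes the carboxyl OH)
Why: Half-saponification of a symmetrical diester, made selective because the barium salt of the half-ester precipitates from methanol as it forms and so escapes the second hydrolysis; no stereocentre.

Step 2
Reactants: 2 13-methoxy-13-oxotridecanoic acid; 3 potassium methyl malonate (potassium 3-methoxy-3-oxopropanoate)
Product: 6 dimethyl 3-oxopentadecanedioate, via acyl imidazolide 4 (not isolated), via acylmalonic half-ester 5 (not isolated)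
Conditions: Im2CO (1,1'-carbonyldiimidazole, 1.2 equiv), THF, rt, 2 h; then 3 (2.0 equiv), MgCl2 (2.0 equiv), Et3N (3.0 equiv), MeCN/THF, rt, 16 h; aq. HCl
Reagents that add atoms: none
Why: The acid is activated as the acyl imidazolide, which C-acylates the chelated magnesium enolate of methyl malonate, and loss of CO2 from the acylmalonate drives this intermolecular decarboxylative crossed Claisen condensation (Masamune–Brooks) to the β-keto ester without touching the distal methyl ester; no stereocentre.

Step 3
Reactants: 6 dimethyl 3-oxopentadecanedioate; 7 aniline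
Product: 8 dimethyl (2Z)-3-(phenylamino)pentadec-2-enedioate
Conditions: 7 (1.05 equiv), p-TsOH·H2O (2 mol %), cyclohexane, reflux, Dean–Stark, 6 h
Reagents that add atoms: none
Why: Acid-catalysed condensation of aniline with the ketone (far more electrophilic than either ester) with azeotropic water removal gives the vinylogous carbamate (enamino ester formation, first stage of the Conrad–Limpach synthesis), the Z geometry being fixed by the N–H···O=C hydrogen bond and the moderate temperature avoiding the Knorr anilide.

Step 4
Reactants: 8 dimethyl (2Z)-3-(phenylamino)pentadec-2-enedioate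
Product: 9 methyl 12-(4-oxo-1,4-dihydroquinolin-2-yl)dodecanoate
Conditions: Ph2O, 250 °C, 20 min (slow addition of 8 to the hot solvent, high dilution); cool, hexane, filter
Reagents that add atoms: none
Why: Conrad–Limpach thermal cyclisation, in which the conjugated ester acylates the ortho carbon of the N-aryl ring with loss of methanol to form the 4-quinolone, while the unconjugated remote methyl ester is inert under these neutral conditions; no stereocentre.

Step 5
Reactants: 9 methyl 12-(4-oxo-1,4-dihydroquinolin-2-yl)dodecanoate
Product: 11 2-(12-hydroxy-12-methyltridecyl)quinolin-4(1H)-one, via methyl ketone 10 (not isolated)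
Conditions: MeMgBr (6 equiv), THF, 0 °C to rt, 4 h; sat. aq. NH4Cl
Reagents that add atoms: methylmagnesium bromide MeMgBr, SMILES C[Mg]Br
Why: Grignard double addition to an ester, in which the first equivalent deprotonates N–H to an unreactive magnesium quinolinolate and the excess adds twice through the methyl ketone to the tertiary alcohol, whose carbon bears two identical methyl groups and so is not a stereocentre.

**Compound list**
1 | dimethyl tridecanedioate | COC(=O)CCCCCCCCCCCC(=O)OC | starting material
2 | 13-methoxy-13-oxotridecanoic acid | COC(=O)CCCCCCCCCCCC(=O)O | intermediate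
3 | potassium methyl malonate (potassium 3-methoxy-3-oxopropanoate) | COC(=O)CC(=O)[O-].[K+] | starting material
4 | methyl 13-(1H-imidazol-1-yl)-13-oxotridecanoate (acyl imidazolide) | COC(=O)CCCCCCCCCCCC(=O)n1ccnc1 | intermediate
5 | 3-methoxy-2-(13-methoxy-13-oxotridecanoyl)-3-oxopropanoic acid (acylmalonic half-ester, present as its magnesium chelate) | COC(=O)CCCCCCCCCCCC(=O)C(C(=O)O)C(=O)OC | intermediate
6 | dimethyl 3-oxopentadecanedioate | COC(=O)CC(=O)CCCCCCCCCCCC(=O)OC | intermediate
7 | aniline | Nc1ccccc1 | starting material
8 | dimethyl (2Z)-3-(phenylamino)pentadec-2-enedioate | COC(=O)/C=C(/CCCCCCCCCCCC(=O)OC)Nc1ccccc1 | intermediate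
9 | methyl 12-(4-oxo-1,4-dihydroquinolin-2-yl)dodecanoate | COC(=O)CCCCCCCCCCCc1cc(=O)c2ccccc2[nH]1 | intermediate
10 | 2-(12-oxotridecyl)quinolin-4(1H)-one (methyl ketone, present as its magnesium salt) | CC(=O)CCCCCCCCCCCc1cc(=O)c2ccccc2[nH]1 | intermediate
11 | 2-(12-hydroxy-12-methyltridecyl)quinolin-4(1H)-one (achiral) | CC(C)(O)CCCCCCCCCCCc1cc(=O)c2ccccc2[nH]1 | target

**Summary**
Total step count: 5. Longest linear sequence: 5 steps (1 → 2 → 6 → 8 → 9 → 11); 3 and 7 are purchased.

The three steps most likely to fail are step 4 (the riskiest), step 5 and step 3.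

Step 3 (enamine formation may stall or divert to the anilide). The fallback sets out from 6 and comes back at 8. Compound 6 is stirred with ammonium acetate in MeOH at rt to give dimethyl (2Z)-3-aminopentadec-2-enedioate F1. The N-phenyl group is then introduced by Buchwald–Hartwig N-arylation of this vinylogous carbamate with bromobenzene (Pd2(dba)3, Xantphos, Cs2CO3, dioxane, 100 °C). This gives 8 without any ketone–aniline condensation.

Step 4 (the 250 °C closure may char or give a low yield). The fallback sets out from 2 and comes back at 9, building the ring by a Camps cyclisation. Compound 2 is converted with oxalyl chloride and catalytic DMF in CH2Cl2 into methyl 13-chloro-13-oxotridecanoate F2. F2 acylates 2'-aminoacetophenone (pyridine, CH2Cl2, 0 °C to rt) to give methyl 13-[(2-acetylphenyl)amino]-13-oxotridecanoate F3. NaOH in dioxane at 110 °C closes the acetyl methyl group onto the amide carbonyl by intramolecular aldol condensation and saponifies the ester. Acidification gives 12-(4-oxo-1,4-dihydroquinolin-2-yl)dodecanoic acid F4. Fischer esterification (MeOH, catalytic H2SO4, reflux) returns 9.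

Step 5 (the magnesium salt of the free quinolone may be insoluble, or addition may stop at ketone 10). The fallback sets out from 9 and comes back at 11, masking the quinolone before the Grignard step. Compound 9 is O-benzylated (benzyl bromide, K2CO3, DMF, 60 °C; O-alkylation is favoured by the 2-alkyl group) to give methyl 12-[4-(benzyloxy)quinolin-2-yl]dodecanoate F5, which is soluble in THF. MeMgBr (3 equiv, THF, 0 °C) converts it into 13-[4-(benzyloxy)quinolin-2-yl]-2-methyltridecan-2-ol F6. Hydrogenolysis (H2 at 1 atm, Pd/C (palladium on carbon), MeOH, rt) removes the benzyl group and gives 11.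

**Further compounds**
F1 | step 3 | dimethyl (2Z)-3-aminopentadec-2-enedioate | COC(=O)/C=C(/CCCCCCCCCCCC(=O)OC)N
F2 | step 4 | methyl 13-chloro-13-oxotridecanoate | COC(=O)CCCCCCCCCCCC(=O)Cl
F3 | step 4 | methyl 13-[(2-acetylphenyl)amino]-13-oxotridecanoate | COC(=O)CCCCCCCCCCCC(=O)Nc1ccccc1C(C)=O
F4 | step 4 | 12-(4-oxo-1,4-dihydroquinolin-2-yl)dodecanoic acid | OC(=O)CCCCCCCCCCCc1cc(=O)c2ccccc2[nH]1
F5 | step 5 | methyl 12-[4-(benzyloxy)quinolin-2-yl]dodecanoate | COC(=O)CCCCCCCCCCCc1cc(OCc2ccccc2)c2ccccc2n1
F6 | step 5 | 13-[4-(benzyloxy)quinolin-2-yl]-2-methyltridecan-2-ol | CC(C)(O)CCCCCCCCCCCc1cc(OCc2ccccc2)c2ccccc2n1
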